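**Retrosynthetic overview**

1. Target 14 ⇐ bis‑MOM (2S)‑flavanone 12 ⇐ racemic cyclopropanol 11 (a 1a‑aryl‑cyclopropa[b]benzofuran‑6b‑ol). The pyranone ring (O1, C2, C3, C4, C4a, C8a) is not closed directly: it grows out of the five‑membered dihydrofuran ring of 11 when the bond shared with the cyclopropane is cut, the cyclopropane CH2 becoming C3.
2. 11 ⇐ zinc‑enolate cyclopropanation of the 2‑aryl‑benzofuran‑3(2H)‑one 9 ⇐ Pd α‑arylation of coumaranone 5 with bromochromene 8 (A/furanone half + B/chromene half).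
3. 5 ⇐ 6‑hydroxybenzofuran‑3(2H)‑one 1 by O‑tert‑prenylation, aromatic Claisen rearrangement (C8 prenyl) and MOM protection; 8 ⇐ 2,2‑dimethyl‑2H‑chromen‑7‑ol 6 by ortho‑bromination and MOM protection.
4. Enabling feature: C2 of the target carries both the ring oxygen O1 and the electron‑rich B‑ring aryl. A radical formed there by β‑scission is tertiary, benzylic and α‑oxygenated, so only the internal cyclopropane bond breaks; the planar C2 radical then takes H from a chiral thiol, and both enantiomers of 11 converge on (2S).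
5. Ring order: A ring, furanone and chromene are bought; cyclopropane (step 7); pyranone C ring by one‑carbon expansion of the furanone (step 8).

Key step: step 8

Remark: compounds 2 and 6 are taken as catalogue compounds; flavanone numbering (O1, C2, C3, C4, C4a–C8a) is used for 12–14 and fused numbering (C1 = CH2, C1a, O2, C2a–C6a, C6b = carbinol carbon) for 11; prenyl = 3‑methylbut‑2‑en‑1‑yl.

**Route**

Step 1
Reactants: 1 6‑hydroxybenzofuran‑3(2H)‑one; 2 tert‑butyl 2‑methylbut‑3‑en‑2‑yl carbonate
Product: 3 6‑(2‑methylbut‑3‑en‑2‑yloxy)benzofuran‑3(2H)‑one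
Conditions: Pd(PPh3)4 (2 mol %), 2 (1.5 equiv), THF, 0 °C → rt
Reagents that add atoms: none
Why: Pd(0)‑catalysed decarboxylative allylic etherification (Tsuji–Trost type), in which the phenoxide of the acidic para‑acyl phenol (not the C2 methylene) attacks the 1,1‑dimethyl‑π‑allyl‑Pd cation at its more substituted terminus under kinetic control.

Step 2
Reactants: 3 6‑(2‑methylbut‑3‑en‑2‑yloxy)benzofuran‑3(2H)‑one
Product: 4 6‑hydroxy‑7‑prenylbenzofuran‑3(2H)‑one
Conditions: N,N‑diethylaniline, 130 °C
Reagents that add atoms: none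
Why: Aromatic Claisen rearrangement ([3,3]) of the tert‑allyl aryl ether should deliver the prenyl group with allylic transposition to C7, the ortho carbon flanked by both ring oxygens (the site preferred in 7‑oxycoumarin‑type systems), the amine solvent suppressing acid‑catalysed chroman formation and any C5 isomer being removed by chromatography.

Step 3
Reactants: 4 6‑hydroxy‑7‑prenylbenzofuran‑3(2H)‑one
Product: 5 6‑(methoxymethoxy)‑7‑prenylbenzofuran‑3(2H)‑one
Conditions: MOMCl, i‑Pr2NEt, CH2Cl2, 0 °C → rt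
Reagents that add atoms: chloromethyl methyl ether (MOMCl), COCCl
Why: O‑Alkylation of the acidic phenol under amine base (Williamson type) gives an acetal that should survive the enolate, organozinc and photoredox steps and can be removed without base.

Step 4
Reactants: 6 2,2‑dimethyl‑2H‑chromen‑7‑ol
Product: 7 6‑bromo‑2,2‑dimethyl‑2H‑chromen‑7‑ol
Conditions: NBS (1.0 equiv), i‑Pr2NH (10 mol %), CH2Cl2, −40 → 0 °C, dark
Reagents that add atoms: N‑bromosuccinimide, O=C1CCC(=O)N1Br
Why: Amine‑catalysed ortho‑selective electrophilic bromination of the phenol should occur at C6 (ortho to OH, para to the ring oxygen, less hindered than C8) much faster than NBS adds to the chromene alkene in a non‑nucleophilic solvent.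

Step 5
Reactants: 7 6‑bromo‑2,2‑dimethyl‑2H‑chromen‑7‑ol
Product: 8 6‑bromo‑7‑(methoxymethoxy)‑2,2‑dimethyl‑2H‑chromene
Conditions: MOMCl, i‑Pr2NEt, CH2Cl2, 0 °C → rt
Reagents that add atoms: chloromethyl methyl ether (MOMCl), COCCl
Why: O‑Alkylation of the phenol under amine base (Williamson type) installs a small ortho group that tolerates the Pd coupling.

Step 6
Reactants: 5 6‑(methoxymethoxy)‑7‑prenylbenzofuran‑3(2H)‑one; 8 6‑bromo‑7‑(methoxymethoxy)‑2,2‑dimethyl‑2H‑chromene
Product: 9 racemic 6‑(methoxymethoxy)‑2‑[7‑(methoxymethoxy)‑2,2‑dimethyl‑2H‑chromen‑6‑yl]‑7‑prenylbenzofuran‑3(2H)‑one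
Conditions: Pd2(dba)3 (2 mol %), XPhos (5 mol %), NaOt‑Bu (2.2 equiv), toluene, 70 °C, degassed; buffered quench and rapid isolation under argon
Reagents that add atoms: none
Why: Pd‑catalysed ketone α‑arylation (oxidative addition of 8, enolate transmetalation, C–C reductive elimination) gives the α‑aryl ketone, whose more acidic C2–H is taken by the second equivalent of base and so shielded from diarylation; C2 is an enolisable stereocentre of no consequence.

Step 7
Reactants: 9 racemic 2‑aryl‑benzofuran‑3(2H)‑one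
Product: 11 racemic cis‑fused cyclopropanol (1a‑aryl‑1,1a‑dihydro‑6bH‑cyclopropa[b]benzofuran‑6b‑ol), via ethylzinc enolate 10 (not isolated)
Conditions: Et2Zn (2.2 equiv), CH2Cl2, −20 °C; then CH2I2 (1.1 equiv), −20 → 0 °C; pH 7 phosphate buffer, filtration through Et3N‑deactivated silica, used at once
Reagents that add atoms: diiodomethane, ICI; diethylzinc, CC[Zn]CC (its EtZn is in intermediate 10 only)
Why: Cyclopropanation of a zinc enolate with a Furukawa carbenoid (the first stage of the Zercher chain extension, known to give cyclopropanols from zinc enolates of simple ketones) should put CH2 across the electron‑rich C2=C3 enolate bond of 10 much faster than a limiting amount of carbenoid attacks the unactivated prenyl and chromene alkenes, the cis ring fusion being the only one possible.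

Step 8
Reactants: 11 racemic cis‑fused cyclopropanol
Product: 12 (2S)‑7‑(methoxymethoxy)‑2‑[7‑(methoxymethoxy)‑2,2‑dimethyl‑2H‑chromen‑6‑yl]‑8‑prenylchroman‑4‑one
Conditions: [Ir(dF(CF3)ppy)2(5,5′‑d(CF3)bpy)]PF6 (2 mol %), chiral cysteine peptide thiol Boc‑Cys‑Pro‑Acpc‑Phe‑NMe2 (10 mol %, Pro opposite in hand to Cys and Phe, peptide enantiomer chosen for 2S), 2,4,6‑collidine (25 mol %), toluene/CH2Cl2, blue LEDs (450 nm), −10 °C, degassed
Reagents that add atoms: none
Why: Proposed new method: the excited Ir(III) photocatalyst oxidises an electron‑rich arene of 11 (the dioxygenated A ring on the carbinol carbon C6b or the chromene B ring on C1a) and collidine‑assisted proton‑coupled electron transfer gives the cyclopropyloxy radical, whose β‑scission cuts the internal C1a–C6b bond; the closest known reaction types are the redox‑neutral photocatalytic PCET ring‑opening isomerisation of cyclic aryl carbinols with a thiol co‑catalyst and the oxidative ring expansion of bicyclic cyclopropanols and siloxycyclopropanes. No ring is closed by cyclisation: the six‑membered pyranone forms by fragmentation of the zero‑atom bridge of the bicyclo[3.1.0] unit, so that the dihydrofuran ring (O2, C1a, C6b, C6a, C2a) grows by the CH2 carbon, which becomes C3 between C2 and the C4 ketone. The selectivity needed is cleavage of the internal bond and not of C6b–CH2, and the substrate secures it because internal cleavage gives a tertiary radical at the future C2 stabilised by both the ring oxygen and the B‑ring aryl, whereas the alternative gives a primary radical. The only stereocentre, C2, is set when this planar radical takes a hydrogen atom from the thiol of the chiral β‑turn peptide, held to the C4 ketone and O1 by hydrogen bonds (precedent: enantioselective hydrogen‑atom transfer from peptide thiols to prochiral tertiary radicals in photocatalytic hydroamination and deracemisation), and since both enantiomers of 11 give the same radical the step is stereoconvergent. The thiyl radical should be reduced by Ir(II) and reprotonated by collidinium faster than it can re‑abstract the C2 hydrogen, and any product re‑oxidised at the B ring and deprotonated at C2 re‑enters the same radical, so the enantiomer ratio is fixed by the hydrogen‑atom transfer alone. Over‑oxidation of the radical to the flavone is limited by the net redox‑neutral cycle, which adds and removes no atoms.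

Step 9
Reactants: 12 (2S)‑bis‑MOM flavanone
Product: 14 (2S)‑7‑hydroxy‑2‑(7‑hydroxy‑2,2‑dimethyl‑2H‑chromen‑6‑yl)‑8‑prenylchroman‑4‑one (target), via bis‑TMS ether 13 (not isolated)
Conditions: TMSOTf (5 equiv), 2,2′‑bipyridyl (7 equiv), MeCN, 0 °C → rt; then H2O, rt
Reagents that add atoms: trimethylsilyl triflate, C[Si](C)(C)OS(=O)(=O)C(F)(F)F (its Me3Si groups are in intermediate 13 only; 14 gains only hydrogen)
Why: Silyl triflate/2,2′‑bipyridyl cleavage of aromatic MOM ethers converts ArO–MOM into ArO–SiMe3, which water hydrolyses, under conditions that should be too mild to ionise the benzylic C2–O1 bond, cyclise the prenyl phenol or open the ring by enolisation, so the C2 configuration is kept.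

**Compound list**

1 | 6‑hydroxy‑1‑benzofuran‑3(2H)‑one | O=C1COc2cc(O)ccc21 | starting material
2 | tert‑butyl 2‑methylbut‑3‑en‑2‑yl carbonate | C=CC(C)(C)OC(=O)OC(C)(C)C | starting material
3 | 6‑[(2‑methylbut‑3‑en‑2‑yl)oxy]‑1‑benzofuran‑3(2H)‑one | O=C1COc2cc(OC(C)(C)C=C)ccc21 | intermediate
4 | 6‑hydroxy‑7‑(3‑methylbut‑2‑en‑1‑yl)‑1‑benzofuran‑3(2H)‑one | O=C1COc2c(CC=C(C)C)c(O)ccc21 | intermediate
5 | 6‑(methoxymethoxy)‑7‑(3‑methylbut‑2‑en‑1‑yl)‑1‑benzofuran‑3(2H)‑one | O=C1COc2c(CC=C(C)C)c(OCOC)ccc21 | intermediate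
6 | 2,2‑dimethyl‑2H‑chromen‑7‑ol | CC1(C)C=Cc2ccc(O)cc2O1 | starting material
7 | 6‑bromo‑2,2‑dimethyl‑2H‑chromen‑7‑ol | CC1(C)C=Cc2cc(Br)c(O)cc2O1 | intermediate
8 | 6‑bromo‑7‑(methoxymethoxy)‑2,2‑dimethyl‑2H‑chromene | CC1(C)C=Cc2cc(Br)c(OCOC)cc2O1 | intermediate
9 | 6‑(methoxymethoxy)‑2‑[7‑(methoxymethoxy)‑2,2‑dimethyl‑2H‑chromen‑6‑yl]‑7‑(3‑methylbut‑2‑en‑1‑yl)‑1‑benzofuran‑3(2H)‑one (racemic, C2 enolisable) | O=C1C(c3cc4C=CC(C)(C)Oc4cc3OCOC)Oc2c(CC=C(C)C)c(OCOC)ccc21 | intermediate
10 | ethylzinc 6‑(methoxymethoxy)‑2‑[7‑(methoxymethoxy)‑2,2‑dimethyl‑2H‑chromen‑6‑yl]‑7‑(3‑methylbut‑2‑en‑1‑yl)‑1‑benzofuran‑3‑olate (zinc enolate of 9) | CC[Zn]Oc1c(-c3cc4C=CC(C)(C)Oc4cc3OCOC)oc2c(CC=C(C)C)c(OCOC)ccc12 | intermediate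
11 | 4‑(methoxymethoxy)‑1a‑[7‑(methoxymethoxy)‑2,2‑dimethyl‑2H‑chromen‑6‑yl]‑3‑(3‑methylbut‑2‑en‑1‑yl)‑1,1a‑dihydro‑6bH‑cyclopropa[b][1]benzofuran‑6b‑ol (racemic; cis ring fusion, the only one possible) | OC12CC1(c3cc4C=CC(C)(C)Oc4cc3OCOC)Oc1c(CC=C(C)C)c(OCOC)ccc12 | intermediate
12 | (2S)‑7‑(methoxymethoxy)‑2‑[7‑(methoxymethoxy)‑2,2‑dimethyl‑2H‑chromen‑6‑yl]‑8‑(3‑methylbut‑2‑en‑1‑yl)‑2,3‑dihydro‑4H‑chromen‑4‑one | CC(C)=CCc1c(OCOC)ccc2c1O[C@H](c1cc3c(cc1OCOC)OC(C)(C)C=C3)CC2=O | intermediate
13 | (2S)‑2‑[2,2‑dimethyl‑7‑(trimethylsilyloxy)‑2H‑chromen‑6‑yl]‑8‑(3‑methylbut‑2‑en‑1‑yl)‑7‑(trimethylsilyloxy)‑2,3‑dihydro‑4H‑chromen‑4‑one | CC(C)=CCc1c(O[Si](C)(C)C)ccc2c1O[C@H](c1cc3c(cc1O[Si](C)(C)C)OC(C)(C)C=C3)CC2=O | intermediate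
14 | (2S)‑7‑hydroxy‑2‑(7‑hydroxy‑2,2‑dimethyl‑2H‑chromen‑6‑yl)‑8‑(3‑methylbut‑2‑en‑1‑yl)‑2,3‑dihydro‑4H‑chromen‑4‑one | CC(C)=CCc1c(O)ccc2c1O[C@H](c1cc3c(cc1O)OC(C)(C)C=C3)CC2=O | target

**Step count**

Total steps: 9. Longest linear sequence: 7 steps (1, 2, 3, 6, 7, 8, 9).

**Steps most likely to fail, with fallbacks**

Step 8. The hydrogen‑atom transfer to the hindered tertiary C2 radical may discriminate its two faces poorly, or the radical may be over‑oxidised towards the flavone. Fallback (known chemistry): setting out from 11, the same PCET ring opening is run with an achiral thiol (2,4,6‑triisopropylbenzenethiol) in place of the peptide, which should give the racemic bis‑MOM flavanone F1. F1 is then resolved kinetically by Noyori–Ikariya asymmetric transfer hydrogenation (RuCl(p‑cymene)(TsDPEN), HCO2H/Et3N, rt, catalyst antipode chosen so that the (2R)‑ketone is reduced). This should leave the (2S)‑ketone untouched and turn the (2R)‑enantiomer into the cis‑(2R,4R)‑flavan‑4‑ol F2, which is separated by chromatography. The route is rejoined at 12.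

Step 7. The zinc carbenoid may also cyclopropanate the prenyl or chromene alkene, or the donor‑substituted cyclopropanol may collapse under acid during work‑up. Fallback: setting out from 9, C‑alkylation of its sodium enolate (NaH, DMF, 0 °C) with excess diiodomethane should give the racemic 2‑(iodomethyl) ketone F3. Iodine–lithium exchange (t‑BuLi, Et2O/pentane, −100 °C) then lets the primary alkyllithium close onto the neighbouring ketone (3‑exo), and a buffered quench should give the cyclopropanol, so that no carbenoid meets the alkenes. The route is rejoined at 11.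

Step 6. Base‑induced self‑condensation of coumaranone 5 and air oxidation of the product enolate may outrun the cross‑coupling. Fallback: setting out from 5, TMSOTf/Et3N (CH2Cl2, 0 °C) should give the aromatic enol silane 6‑(methoxymethoxy)‑7‑prenyl‑3‑(trimethylsilyloxy)benzofuran F4. F4 is coupled with 8 by fluoride‑promoted enol‑silane arylation (Pd(dba)2/P(t‑Bu)3, ZnF2, CsF, DMF, 80 °C), so that no free alkali enolate of 5 is present. Aqueous work‑up rejoins the route at 9.

**Further compounds**

F1 | step 8 | racemic 7‑(methoxymethoxy)‑2‑[7‑(methoxymethoxy)‑2,2‑dimethyl‑2H‑chromen‑6‑yl]‑8‑(3‑methylbut‑2‑en‑1‑yl)‑2,3‑dihydro‑4H‑chromen‑4‑one | CC(C)=CCc1c(OCOC)ccc2c1OC(c1cc3c(cc1OCOC)OC(C)(C)C=C3)CC2=O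
F2 | step 8 | (2R,4R)‑7‑(methoxymethoxy)‑2‑[7‑(methoxymethoxy)‑2,2‑dimethyl‑2H‑chromen‑6‑yl]‑8‑(3‑methylbut‑2‑en‑1‑yl)‑3,4‑dihydro‑2H‑chromen‑4‑ol (2,4‑cis) | CC(C)=CCc1c(OCOC)ccc2c1O[C@@H](c1cc3c(cc1OCOC)OC(C)(C)C=C3)C[C@H]2O
F3 | step 7 | racemic 2‑(iodomethyl)‑6‑(methoxymethoxy)‑2‑[7‑(methoxymethoxy)‑2,2‑dimethyl‑2H‑chromen‑6‑yl]‑7‑(3‑methylbut‑2‑en‑1‑yl)‑1‑benzofuran‑3(2H)‑one | O=C1C(CI)(c3cc4C=CC(C)(C)Oc4cc3OCOC)Oc2c(CC=C(C)C)c(OCOC)ccc21
F4 | step 6 | 6‑(methoxymethoxy)‑7‑(3‑methylbut‑2‑en‑1‑yl)‑3‑(trimethylsilyloxy)‑1‑benzofuran | C[Si](C)(C)Oc1coc2c(CC=C(C)C)c(OCOC)ccc12
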